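All runs come from a simulation with constants of no real substance.

Two constants read from your north readings give the height of the peak, so I reckon with the fraction left and not the fraction made. You wanted a quick number, and this flask is charged as the north run.

in all of them: free monomer 0.010 M

| charge | transfer agent | initiator | remark | time |
|---|---|---|---|---|
| north | 0.10 mM | 5 mol% | the very flask that is asked about, followed so far |  |
| south-west | 0.10 mM | 2.5 mol% | run made earlier |  |
| flask | 0.100 mM | 5 mol% |  | 8.0 d |

- north (time / h: monomer in chains / %): 1.00: 53.8; 3.00: 94.1; 12.0: 87.6; 40.0: 75.0
- south-west (time / d: monomer in chains / %): 0.0556: 48.1; 0.250: 96.6; 1.25: 89.5; 6.00: 75.8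

(scatter of a reading: 1 percentage point)

- when, up to 8.0 d, the flask holds most monomer in chains
- the amount of monomer in chains, in percent of the free monomer charged, at that time



At 1.00 h the north run has 46.2% of the charge outside chains, which gives an uptake constant of 0.772 h⁻¹. From 3.00 h to 12.0 h the fraction of chains kept gives a loss constant of 0.00795 h⁻¹. Their quotient is the uptake-to-loss ratio, a selectivity factor, and here it is 97.1. For first-order uptake followed by first-order loss with a large ratio, the fraction missing at the peak is close to ln(ratio)/ratio, here 4.71%. So I commit to a peak of 95.3%, as a reading with its scatter.

The same constants put the peak at 0.249 d. But the 3.00 h reading of 94.1% stands above the 90.1% that steady uptake allows, so I expect an earlier peak.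

The forecast says 0.14 d and 95%: “Monomer goes into chains quickly, then the chains slowly lose it.” Its time is earlier than that of my constants.

The flask peaks at 0.159 d with 94.6% in chains, and the forecast holds on both.

    free monomer + initiator → living end + monomer in chains (k = 67.0 M⁻¹ h⁻¹)
    free monomer + living end → monomer in chains + living end, rate k2*[living end]*[free monomer] (k = 6100 M⁻¹ h⁻¹)
    living end + transfer agent → dead chain (kL = 820 M⁻¹ h⁻¹)
    monomer in chains + initiator ⇌ isomer of the product + initiator, rate k4*[initiator]*[monomer in chains] forward; the back reaction follows from the equilibrium constant (K = 0.370, k = 70.0 M⁻¹ h⁻¹)

The ratio put 4.71% outside chains at the peak. At the best time, 0.159 d, this flask has 5.40% outside chains, of which 4.35% is isomer of the product and 1.01% free monomer. The largest single effect on the height is the conversion of chains into that isomer: the run without it reaches 100% against 94.6%. Read the same way, the south-west run has a ratio of 155, which gives 96.7%, and its highest value without the scatter is 96.4%.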